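Assumption: the target is read as the (7S,8R,7'S,8'R)-syringaresinol core (cis-fused furofuran, both aryl groups exo) whose two syringyl oxygens carry a (7R,8S)-erythro guaiacylglycerol unit (unit A, free phenol) and a (7S,8S)-threo unit (unit E), the guaiacyl oxygen of unit E carrying a (7S,8R)-erythro guaiacylglycerol unit (unit F, free phenol); lignan numbering (C7 benzylic, C8, C9) is used for every C3 chain.

## Retrosynthetic overview

1. Target ⇒ its bis-tosylate (two aryl O–S bonds, cleaved last).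
2. Unit E, C7–C8 bond ⇒ core-bound aryloxyacetaldehyde already carrying unit A + a benzaldehyde carrying unit F (syn enamine aldol, then reduction).
3. Units A and F, C7–C8 bonds ⇒ aryloxyacetaldehydes + vanillin tosylate (proline anti aldols); the aryloxyacetaldehydes come from a hydroxyethyl ether (oxidation) and from allyl ethers (alkene cleavage).
4. End-differentiated syringaresinol core ⇒ pentaol ⇒ trans-α,β-disubstituted γ-butyrolactone ⇒ L-proline aldol of O-allylsyringaldehyde with methyl 4-oxobutanoate (first stereocentre), then lactone-enolate aldol with a second, differently O-substituted syringaldehyde.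
5. Ring order: a temporary γ-butyrolactone first, then both tetrahydrofuran rings of the furofuran in one cyclodehydration; all benzene rings are bought.

## Route

Step 1
Reactants: 1 syringaldehyde; 2 allyl bromide
Product: 3 O-allylsyringaldehyde [4-(allyloxy)-3,5-dimethoxybenzaldehyde]
Conditions: K2CO3, DMF, 60 °C
Reagents that add atoms: none
Why: Williamson etherification of the acidic phenol with a reactive allylic bromide is routine and creates no stereocentre; the allyl group is the latent C8–C9 of unit E.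

Step 2
Reactants: 3 O-allylsyringaldehyde; 4 methyl 4-oxobutanoate
Product: 7 hydroxy lactone (4R)-4-{(R)-[4-(allyloxy)-3,5-dimethoxyphenyl](hydroxy)methyl}oxolan-2-one, via anti-aldol aldehyde 5 (not isolated), via hydroxy ester diol 6 (not isolated)
Conditions: L-proline (20 mol%), DMF, 4 °C, 4 (2 equiv) added over 24 h; then MeOH, NaBH4, −10 °C; aq. HCl work-up
Reagents that add atoms: none
Why: Proline-catalysed direct cross-aldol (enamine catalysis through the hydrogen-bonded Houk–List transition state), a known reaction of methyl 4-oxobutanoate with alkoxybenzaldehydes, in which the (E)-enamine of L-proline adds to the non-enolisable aldehyde to set the future C8 as R together with the anti carbinol, and immediate borohydride reduction with lactonisation of the primary alcohol fixes the product before the α-centre can epimerise.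

Step 3
Reactants: 1 syringaldehyde; 8 2-bromoethyl benzoate
Product: 9 2-(4-formyl-2,6-dimethoxyphenoxy)ethyl benzoate
Conditions: K2CO3, KI (cat.), DMF, 70 °C
Reagents that add atoms: none
Why: Williamson etherification without a stereocentre; the benzoate masks the hydroxyethyl group (latent C8–C9 of unit A) during the enolate chemistry of step 4 and is removed for free by the hydride of step 5.

Step 4
Reactants: 7 hydroxy lactone; 9 2-(4-formyl-2,6-dimethoxyphenoxy)ethyl benzoate
Product: 10 3,4-trans-disubstituted lactone (3S,4R; both epimers at the new carbinol carbon)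
Conditions: LiN(iPr)2 (2.2 equiv), THF, −78 °C; then 9, −78 °C; aq. NH4Cl
Reagents that add atoms: none
Why: Aldol addition of the lactone enolate (formed as the alkoxide–enolate dianion, which cannot translactonise) to the aryl aldehyde takes place on the ring face anti to the C4 substituent, giving the 3,4-trans lactone and thereby C8' (R in the furofuran), while the new carbinol centre is uncontrolled and is erased in step 5.

Step 5
Reactants: 10 3,4-trans-disubstituted lactone
Product: 12 syringaresinol 4-O-(2-hydroxyethyl) 4'-O-allyl diether (7S,8R,7'S,8'R), via pentaol 11 (not isolated)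
Conditions: LiAlH4, THF, 0 °C → rt, Fieser work-up (H2O, aq. NaOH); crude 11, TsOH·H2O (20 mol%), CH2Cl2 (0.01 M), 0 °C → rt, NaHCO3 quench at full conversion
Reagents that add atoms: none
Why: Hydride reduction opens the lactone and cleaves the benzoate, and the acid-catalysed SN1 cyclodehydration of the 1,4-diaryl-2,3-bis(hydroxymethyl)butane-1,4-diol (a known furofuran-lignan ring closure) ionises both electron-rich benzylic alcohols so that each cation is captured 5-exo by the 1,4-related primary hydroxyl anti to the neighbouring ring substituent, which sets 7S and 7'S (both aryl groups exo) whatever the carbinol configurations were.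

Step 6
Reactants: 12 syringaresinol 4-O-(2-hydroxyethyl) 4'-O-allyl diether
Product: 13 syringaresinol 4-O-(2-oxoethyl) 4'-O-allyl diether (aryloxyacetaldehyde)
Conditions: Dess–Martin periodinane (1.3 equiv), NaHCO3, CH2Cl2, 0 °C → rt; used at once
Reagents that add atoms: none
Why: Dess–Martin oxidation of the only hydroxyl gives the aryloxyacetaldehyde under neutral conditions that leave the allyl ether and the acid-sensitive furofuran untouched; no stereocentre is involved.

Step 7
Reactants: 14 vanillin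
Product: 15 vanillin tosylate (4-formyl-2-methoxyphenyl 4-methylbenzenesulfonate)
Conditions: TsCl, Et3N, DMAP (cat.), CH2Cl2, 0 °C → rt
Reagents that add atoms: p-toluenesulfonyl chloride, Cc1ccc(cc1)S(Cl)(=O)=O
Why: O-Sulfonylation of the phenol gives an acceptor aldehyde that is electron-poorer than an alkoxybenzaldehyde, inert to amine catalysts and borohydrides, and later cleavable without base or acid; no stereocentre.

Step 8
Reactants: 13 core aryloxyacetaldehyde; 15 vanillin tosylate
Product: 17 core diether carrying unit A as its (7R,8S)-erythro 7,9-diol with the aryl tosylate and the 4'-O-allyl group, via aldol aldehyde 16 (not isolated)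
Conditions: D-proline (30 mol%), 15 (5 equiv), DMF, 4 °C, 13 added over 24 h, then 24 h; then MeOH, NaBH4, −20 °C; minor diastereomers removed by chromatography
Reagents that add atoms: none
Why: Proposed new method: enamine cross-aldol with an α-aryloxyacetaldehyde donor, in which D-proline condenses with 13 to the (E)-enamine that adds through the hydrogen-bonded Houk–List chair to the activated non-enolisable aldehyde 15 (kept in excess while 13 is fed slowly to suppress donor self-aldol) to give the anti (2R,3R) aldehyde, reduced at once to the (7R,8S)-erythro diol, the closest known reaction type being the proline-catalysed anti cross-aldol of α-alkoxy- and α-silyloxyacetaldehyde donors and of alkyl aldehydes with aryl aldehydes, not yet shown for aryloxyacetaldehydes.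

Step 9
Reactants: 17 core diether carrying unit A
Product: 19 core 4'-O-(2-oxoethyl) ether carrying unit A, via glycol 18 (not isolated)
Conditions: OsO4 (2 mol%), NaIO4 (4 equiv), 2,6-lutidine, dioxane/H2O 3:1, rt; used at once
Reagents that add atoms: OsO4, O=[Os](=O)(=O)=O; NaIO4, [Na+].[O-]I(=O)(=O)=O
Why: Lemieux–Johnson cleavage (catalytic dihydroxylation, then periodate glycol cleavage) acts on the only alkene and spares the 1,3-diol and the tosylate; the glycol carbinol is transient and no existing stereocentre is touched.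

Step 10
Reactants: 20 O-allylvanillin [4-(allyloxy)-3-methoxybenzaldehyde]
Product: 22 2-(4-formyl-2-methoxyphenoxy)acetaldehyde, via glycol 21 (not isolated)
Conditions: OsO4 (2 mol%), NaIO4 (4 equiv), 2,6-lutidine, dioxane/H2O 3:1, rt; used at once
Reagents that add atoms: OsO4, O=[Os](=O)(=O)=O; NaIO4, [Na+].[O-]I(=O)(=O)=O
Why: Lemieux–Johnson cleavage of the allyl ether gives the aryloxyacetaldehyde while the aromatic aldehyde is inert; no stereocentre.

Step 11
Reactants: 22 2-(4-formyl-2-methoxyphenoxy)acetaldehyde; 15 vanillin tosylate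
Product: 24 benzaldehyde carrying unit F as its (7S,8R)-erythro 7,9-diol with the aryl tosylate, via aldol aldehyde 23 (not isolated)
Conditions: L-proline (30 mol%), 15 (4 equiv), DMF, 4 °C, 22 added over 24 h; then MeCN/AcOH, NaBH(OAc)3, −20 → 0 °C
Reagents that add atoms: none
Why: Proposed new method: the same aryloxyacetaldehyde enamine cross-aldol, here with L-proline on achiral partners, where only the aliphatic formyl group of 22 can form an enamine and it adds to the more electrophilic aldehyde 15 present in excess to give the anti (2S,3S) aldehyde, which hydroxyl-directed triacetoxyborohydride reduction converts to the (7S,8R)-erythro diol without touching the aryl aldehyde, the closest known reaction type being the proline anti cross-aldol of α-oxyaldehyde donors and the directed reduction of β-hydroxy carbonyl compounds.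

Step 12
Reactants: 19 core 4'-O-(2-oxoethyl) ether carrying unit A; 24 benzaldehyde carrying unit F
Product: 26 bis-tosylate of the target (units A, E and F in place), via aldol aldehyde 25 (not isolated)
Conditions: O-tert-butyl-L-threonine (30 mol%), 24 (3 equiv), N-methylpyrrolidone with H2O (3 equiv), 4 °C → rt, 19 added over 24 h; then MeCN/AcOH, NaBH(OAc)3, −20 → 0 °C; excess 24 recovered
Reagents that add atoms: none
Why: Proposed new method: syn-selective primary-amine enamine aldol of an aryloxyacetaldehyde, in which O-tert-butyl-L-threonine forms a secondary enamine whose N–H hydrogen-bonds to the aryloxy oxygen and a flanking methoxy group and so holds the (Z)-enamine, while the carboxylic acid delivers aldehyde 24 in the same facial sense as L-proline, so that C7 becomes S as in step 11 but C8 has the opposite relative sense, giving the syn (2R,3S) aldehyde and after directed reduction the (7S,8S)-threo unit E, the closest known reaction type being the threonine-type primary-amine syn-aldol of α-hydroxy and α-alkoxy ketones through hydrogen-bonded (Z)-enamines.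

Step 13
Reactants: 26 bis-tosylate of the target
Product: 27 target CNP0316493.3
Conditions: Mg turnings (20 equiv), MeOH, rt, sonication; aq. NH4Cl
Reagents that add atoms: none
Why: Reductive S–O cleavage of aryl tosylates by electron transfer from Mg in MeOH is a known mild deprotection that frees both guaiacyl phenols without acid or strong base, so the benzylic alcohols, the aryl alkyl ethers and the furofuran keep their configuration.

## Compound list

1 | syringaldehyde (4-hydroxy-3,5-dimethoxybenzaldehyde) | COc1cc(C=O)cc(OC)c1O | starting material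
2 | allyl bromide | C=CCBr | starting material
3 | 4-(allyloxy)-3,5-dimethoxybenzaldehyde | C=CCOc1c(OC)cc(C=O)cc1OC | intermediate
4 | methyl 4-oxobutanoate | COC(=O)CCC=O | starting material
5 | methyl (3S,4R)-4-[4-(allyloxy)-3,5-dimethoxyphenyl]-3-formyl-4-hydroxybutanoate (not isolated) | O=C[C@@H](CC(=O)OC)[C@@H](O)c1cc(OC)c(OCC=C)c(OC)c1 | intermediate
6 | methyl (3R,4R)-4-[4-(allyloxy)-3,5-dimethoxyphenyl]-4-hydroxy-3-(hydroxymethyl)butanoate (not isolated) | OC[C@@H](CC(=O)OC)[C@@H](O)c1cc(OC)c(OCC=C)c(OC)c1 | intermediate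
7 | (4R)-4-{(R)-[4-(allyloxy)-3,5-dimethoxyphenyl](hydroxy)methyl}oxolan-2-one | O=C1C[C@H](CO1)[C@@H](O)c2cc(OC)c(OCC=C)c(OC)c2 | intermediate
8 | 2-bromoethyl benzoate | BrCCOC(=O)c1ccccc1 | starting material
9 | 2-(4-formyl-2,6-dimethoxyphenoxy)ethyl benzoate | O=Cc1cc(OC)c(OCCOC(=O)c2ccccc2)c(OC)c1 | intermediate
10 | (3S,4R)-4-{(R)-[4-(allyloxy)-3,5-dimethoxyphenyl](hydroxy)methyl}-3-{[4-(2-benzoyloxyethoxy)-3,5-dimethoxyphenyl](hydroxy)methyl}oxolan-2-one (3,4-trans; both epimers at the new carbinol carbon) | O=C1[C@H](C(O)c2cc(OC)c(OCCOC(=O)c3ccccc3)c(OC)c2)[C@H](CO1)[C@@H](O)c4cc(OC)c(OCC=C)c(OC)c4 | intermediate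
11 | (1R,2R,3R)-1-[4-(allyloxy)-3,5-dimethoxyphenyl]-4-[4-(2-hydroxyethoxy)-3,5-dimethoxyphenyl]-2,3-bis(hydroxymethyl)butane-1,4-diol (both C4 epimers; not isolated) | OC[C@H](C(O)c1cc(OC)c(OCCO)c(OC)c1)[C@H](CO)[C@@H](O)c2cc(OC)c(OCC=C)c(OC)c2 | intermediate
12 | 2-{4-[(1S,3aR,4S,6aR)-4-(4-allyloxy-3,5-dimethoxyphenyl)tetrahydro-1H,3H-furo[3,4-c]furan-1-yl]-2,6-dimethoxyphenoxy}ethanol, i.e. (7S,8R,7'S,8'R)-syringaresinol 4-O-(2-hydroxyethyl) 4'-O-allyl diether | OCCOc1c(OC)cc(cc1OC)[C@H]2OC[C@H]3[C@@H]2CO[C@@H]3c4cc(OC)c(OCC=C)c(OC)c4 | intermediate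
13 | the corresponding acetaldehyde, (7S,8R,7'S,8'R)-syringaresinol 4-O-(2-oxoethyl) 4'-O-allyl diether | O=CCOc1c(OC)cc(cc1OC)[C@H]2OC[C@H]3[C@@H]2CO[C@@H]3c4cc(OC)c(OCC=C)c(OC)c4 | intermediate
14 | vanillin (4-hydroxy-3-methoxybenzaldehyde) | COc1cc(C=O)ccc1O | starting material
15 | 4-formyl-2-methoxyphenyl 4-methylbenzenesulfonate (vanillin tosylate) | COc1cc(C=O)ccc1OS(=O)(=O)c2ccc(C)cc2 | intermediate
16 | (7S,8R,7'S,8'R)-syringaresinol 4'-O-allyl ether 4-O-{(1R,2R)-1-hydroxy-1-[3-methoxy-4-(tosyloxy)phenyl]-3-oxopropan-2-yl} ether (not isolated) | COc1cc([C@@H](O)[C@H](C=O)Oc2c(OC)cc(cc2OC)[C@H]3OC[C@H]4[C@@H]3CO[C@@H]4c5cc(OC)c(OCC=C)c(OC)c5)ccc1OS(=O)(=O)c6ccc(C)cc6 | intermediate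
17 | (7S,8R,7'S,8'R)-syringaresinol 4'-O-allyl ether 4-O-{(1R,2S)-1,3-dihydroxy-1-[3-methoxy-4-(tosyloxy)phenyl]propan-2-yl} ether (unit A, erythro) | COc1cc([C@@H](O)[C@H](CO)Oc2c(OC)cc(cc2OC)[C@H]3OC[C@H]4[C@@H]3CO[C@@H]4c5cc(OC)c(OCC=C)c(OC)c5)ccc1OS(=O)(=O)c6ccc(C)cc6 | intermediate
18 | the 4'-O-(2,3-dihydroxypropyl) analogue of 17 (both glycol epimers; not isolated) | COc1cc([C@@H](O)[C@H](CO)Oc2c(OC)cc(cc2OC)[C@H]3OC[C@H]4[C@@H]3CO[C@@H]4c5cc(OC)c(OCC(O)CO)c(OC)c5)ccc1OS(=O)(=O)c6ccc(C)cc6 | intermediate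
19 | the 4'-O-(2-oxoethyl) analogue of 17 (aryloxyacetaldehyde carrying unit A) | COc1cc([C@@H](O)[C@H](CO)Oc2c(OC)cc(cc2OC)[C@H]3OC[C@H]4[C@@H]3CO[C@@H]4c5cc(OC)c(OCC=O)c(OC)c5)ccc1OS(=O)(=O)c6ccc(C)cc6 | intermediate
20 | 4-(allyloxy)-3-methoxybenzaldehyde (O-allylvanillin) | C=CCOc1ccc(C=O)cc1OC | starting material
21 | 4-(2,3-dihydroxypropoxy)-3-methoxybenzaldehyde (racemic glycol; not isolated) | OCC(O)COc1ccc(C=O)cc1OC | intermediate
22 | 2-(4-formyl-2-methoxyphenoxy)acetaldehyde | O=CCOc1ccc(C=O)cc1OC | intermediate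
23 | 4-{[(1S,2S)-1-hydroxy-1-[3-methoxy-4-(tosyloxy)phenyl]-3-oxopropan-2-yl]oxy}-3-methoxybenzaldehyde (not isolated) | O=Cc1ccc(O[C@H](C=O)[C@@H](O)c2ccc(OS(=O)(=O)c3ccc(C)cc3)c(OC)c2)c(OC)c1 | intermediate
24 | 4-{[(1S,2R)-1,3-dihydroxy-1-[3-methoxy-4-(tosyloxy)phenyl]propan-2-yl]oxy}-3-methoxybenzaldehyde (unit F, erythro) | O=Cc1ccc(O[C@H](CO)[C@@H](O)c2ccc(OS(=O)(=O)c3ccc(C)cc3)c(OC)c2)c(OC)c1 | intermediate
25 | 26 with C9 of unit E still a formyl group, (2R,3S)-syn aldol aldehyde (not isolated) | COc1cc([C@@H](O)[C@H](CO)Oc2c(OC)cc(cc2OC)[C@H]3OC[C@H]4[C@@H]3CO[C@@H]4c5cc(OC)c(O[C@@H](C=O)[C@@H](O)c6ccc(O[C@H](CO)[C@@H](O)c7ccc(OS(=O)(=O)c8ccc(C)cc8)c(OC)c7)c(OC)c6)c(OC)c5)ccc1OS(=O)(=O)c9ccc(C)cc9 | intermediate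
26 | target in which both guaiacyl phenols (units A and F) are 4-methylbenzenesulfonates; unit A (7R,8S), unit E (7S,8S), unit F (7S,8R), core (7S,8R,7'S,8'R) | COc1cc([C@@H](O)[C@H](CO)Oc2c(OC)cc(cc2OC)[C@H]3OC[C@H]4[C@@H]3CO[C@@H]4c5cc(OC)c(O[C@@H](CO)[C@@H](O)c6ccc(O[C@H](CO)[C@@H](O)c7ccc(OS(=O)(=O)c8ccc(C)cc8)c(OC)c7)c(OC)c6)c(OC)c5)ccc1OS(=O)(=O)c9ccc(C)cc9 | intermediate
27 | CNP0316493.3: (7S,8R,7'S,8'R)-syringaresinol 4-O-[(1R,2S)-1,3-dihydroxy-1-(4-hydroxy-3-methoxyphenyl)propan-2-yl] 4'-O-[(1S,2S)-1,3-dihydroxy-1-{4-[(1S,2R)-1,3-dihydroxy-1-(4-hydroxy-3-methoxyphenyl)propan-2-yl]oxy-3-methoxyphenyl}propan-2-yl] diether | COc1cc([C@@H](O)[C@H](CO)Oc2c(OC)cc([C@H]3OC[C@H]4[C@@H]3CO[C@@H]4c3cc(OC)c(O[C@@H](CO)[C@@H](O)c4ccc(O[C@H](CO)[C@@H](O)c5ccc(O)c(OC)c5)c(OC)c4)c(OC)c3)cc2OC)ccc1O | target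

## Step count and risks

Total steps: 13. Longest linear sequence: 9 (steps 1, 2, 4, 5, 6, 8, 9, 12, 13); steps 3, 7, 10 and 11 are side branches.

Three steps most likely to fail:

Step 12 (proposed new syn aldol). The risks are untested syn control, slow addition to the electron-rich aldehyde 24, and donor self-aldol. The fallback uses known chemistry, an auxiliary-controlled Evans syn-aldol of an aryloxyacetyl imide; it sets out from 17 and comes back at 26. The allyl ether of 17 is removed with Pd(PPh3)4 (zerovalent palladium) and morpholine to give the syringyl phenol F1. F1 is O-alkylated (K2CO3, acetone) with (R)-4-benzyl-3-(bromoacetyl)oxazolidin-2-one to give the aryloxyacetyl imide F2. The dibutylboron (Z)-enolate of F2 (Bu2BOTf, iPr2NEt, CH2Cl2, −78 °C, with extra Bu2BOTf tying up the four free hydroxyls as borinates) adds to 24 to give the syn adduct F3 with the (7S,8R) configuration. LiBH4 in THF/MeOH then removes the auxiliary reductively, and the resulting primary alcohol is 26.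

Step 8 (proposed new anti aldol, first use on the core). The risks are donor self-aldol and a modest anti:syn ratio. The fallback uses known chemistry, Evans syn-aldol followed by Mitsunobu inversion of the benzylic carbinol; it sets out from 13 and comes back at 17. Pinnick oxidation of 13 (NaClO2, NaH2PO4, 2-methyl-2-butene) gives the aryloxyacetic acid F4. Its pivaloyl mixed anhydride acylates lithiated (R)-4-benzyloxazolidin-2-one to give the imide F5. Bu2BOTf/iPr2NEt and then 15 give the syn adduct F6, which has the correct C8 and the epimeric C7. 4-Nitrobenzoic acid, PPh3 and diisopropyl azodicarboxylate invert C7 to give the 4-nitrobenzoate F7. LiBH4 cleaves auxiliary and ester to give 17.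

Step 11 (proposed new anti aldol on a dialdehyde). The risks are chemoselectivity between the two formyl groups of 22 and selectivity of the reduction. The fallback uses known chemistry on a donor without a free aromatic aldehyde; it sets out from 15 and comes back at 24. Bought methyl vanillate is O-alkylated (K2CO3, acetone) with (S)-4-benzyl-3-(bromoacetyl)oxazolidin-2-one to give the imide F8. Its boron enolate (Bu2BOTf, iPr2NEt) adds to 15 to give the syn adduct F9. Mitsunobu inversion with 4-nitrobenzoic acid gives the ester F10. LiBH4 reduces the imide, the nitrobenzoate and the aryl methyl ester to give the triol F11. DDQ in CH2Cl2/H2O oxidises only the electron-rich 4-alkoxybenzylic primary alcohol of F11 to the aldehyde, which is 24.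

## Further compounds

F1 | step 12 | (7S,8R,7'S,8'R)-syringaresinol 4-O-{(1R,2S)-1,3-dihydroxy-1-[3-methoxy-4-(tosyloxy)phenyl]propan-2-yl} ether with free 4'-phenol | COc1cc([C@@H](O)[C@H](CO)Oc2c(OC)cc(cc2OC)[C@H]3OC[C@H]4[C@@H]3CO[C@@H]4c5cc(OC)c(O)c(OC)c5)ccc1OS(=O)(=O)c6ccc(C)cc6
F2 | step 12 | F1 O-alkylated at the 4'-phenol with the 2-[(4R)-4-benzyl-2-oxooxazolidin-3-yl]-2-oxoethyl group | COc1cc([C@@H](O)[C@H](CO)Oc2c(OC)cc(cc2OC)[C@H]3OC[C@H]4[C@@H]3CO[C@@H]4c5cc(OC)c(OCC(=O)N6[C@H](Cc7ccccc7)COC6=O)c(OC)c5)ccc1OS(=O)(=O)c8ccc(C)cc8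
F3 | step 12 | Evans syn adduct of F2 with 24, (2R,3S)-3-hydroxy-2-aryloxy-3-arylpropanoyl imide of (4R)-4-benzyloxazolidin-2-one (unit E as 7S,8R with C9 as the imide) | COc1cc([C@@H](O)[C@H](CO)Oc2c(OC)cc(cc2OC)[C@H]3OC[C@H]4[C@@H]3CO[C@@H]4c5cc(OC)c(O[C@@H](C(=O)N6[C@H](Cc7ccccc7)COC6=O)[C@@H](O)c6ccc(O[C@H](CO)[C@@H](O)c7ccc(OS(=O)(=O)c8ccc(C)cc8)c(OC)c7)c(OC)c6)c(OC)c5)ccc1OS(=O)(=O)c9ccc(C)cc9
F4 | step 8 | (7S,8R,7'S,8'R)-syringaresinol 4'-O-allyl ether 4-O-(carboxymethyl) ether | OC(=O)COc1c(OC)cc(cc1OC)[C@H]2OC[C@H]3[C@@H]2CO[C@@H]3c4cc(OC)c(OCC=C)c(OC)c4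
F5 | step 8 | (4R)-4-benzyl-3-(aryloxyacetyl)oxazolidin-2-one derived from F4 | O=C(COc1c(OC)cc(cc1OC)[C@H]2OC[C@H]3[C@@H]2CO[C@@H]3c4cc(OC)c(OCC=C)c(OC)c4)N5[C@H](Cc6ccccc6)COC5=O
F6 | step 8 | Evans syn adduct of F5 with 15, (4R)-4-benzyl-3-[(2R,3S)-3-hydroxy-3-(3-methoxy-4-tosyloxyphenyl)-2-(aryloxy)propanoyl]oxazolidin-2-one | O=C([C@H](Oc1c(OC)cc(cc1OC)[C@H]2OC[C@H]3[C@@H]2CO[C@@H]3c4cc(OC)c(OCC=C)c(OC)c4)[C@@H](O)c5ccc(OS(=O)(=O)c6ccc(C)cc6)c(OC)c5)N7[C@H](Cc8ccccc8)COC7=O
F7 | step 8 | C3-inverted 4-nitrobenzoate of F6, (2R,3R) | O=C([C@H](Oc1c(OC)cc(cc1OC)[C@H]2OC[C@H]3[C@@H]2CO[C@@H]3c4cc(OC)c(OCC=C)c(OC)c4)[C@H](OC(=O)c5ccc(cc5)[N+](=O)[O-])c6ccc(OS(=O)(=O)c7ccc(C)cc7)c(OC)c6)N8[C@H](Cc9ccccc9)COC8=O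
F8 | step 11 | methyl 4-{2-[(4S)-4-benzyl-2-oxooxazolidin-3-yl]-2-oxoethoxy}-3-methoxybenzoate | COC(=O)c1ccc(OCC(=O)N2[C@@H](Cc3ccccc3)COC2=O)c(OC)c1
F9 | step 11 | Evans syn adduct of F8 with 15, methyl 4-{[(2S,3R)-1-[(4S)-4-benzyl-2-oxooxazolidin-3-yl]-3-hydroxy-3-(3-methoxy-4-tosyloxyphenyl)-1-oxopropan-2-yl]oxy}-3-methoxybenzoate | COC(=O)c1ccc(O[C@H](C(=O)N2[C@@H](Cc3ccccc3)COC2=O)[C@H](O)c4ccc(OS(=O)(=O)c5ccc(C)cc5)c(OC)c4)c(OC)c1
F10 | step 11 | C3-inverted 4-nitrobenzoate of F9, (2S,3S) | COC(=O)c1ccc(O[C@H](C(=O)N2[C@@H](Cc3ccccc3)COC2=O)[C@@H](OC(=O)c4ccc(cc4)[N+](=O)[O-])c5ccc(OS(=O)(=O)c6ccc(C)cc6)c(OC)c5)c(OC)c1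
F11 | step 11 | 4-{(1S,2R)-1,3-dihydroxy-2-[4-(hydroxymethyl)-2-methoxyphenoxy]propyl}-2-methoxyphenyl 4-methylbenzenesulfonate | OCc1ccc(O[C@H](CO)[C@@H](O)c2ccc(OS(=O)(=O)c3ccc(C)cc3)c(OC)c2)c(OC)c1
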